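**Retrosynthetic overview**
1. Vidalol B is a 2-bromophloroglucinol core with two identical 2,3-dibromo-4,5-dihydroxybenzyl arms. Both CH2–C5(catechol ring) bonds are cut at once, giving a central bis(o-quinone methide) equivalent and two molecules of 3,4-dibromocatechol.
2. Enabling feature: each CH2 sits on a central-ring carbon (C4, C6) between two phenolic OH groups and para to the third, so a CH2–NMe2 arm ionizes to an o-quinone methide. Its partner, C5 of the catechol ring, is para to the C2–OH, and the C2–Br leaves the central ring without any C–H.
3. Bis-electrophile: 1-bromo-2,4,6-trimethoxybenzene → 2-bromophloroglucinol → double Mannich base.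
4. Nucleophile: 2,3-dibromophenol → ortho-formylation → Dakin oxidation → 3,4-dibromocatechol.
5. No ring is formed in the route: the three benzene rings and all five bromines are bought. The last step makes both diarylmethane bonds and needs no protecting group.

Key step: step 5

Remark on the chemistry: vidalol B has no stereocentre or other stereogenic element, so the SMILES defines one achiral compound and no stereocontrol is required.

**Step 1**
Reactants: 1 2,3-dibromophenol
Product: 2 3,4-dibromo-2-hydroxybenzaldehyde
Conditions: (CH2O)n, MgCl2, Et3N, THF, reflux; then 1 M HCl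
Reagents that add atoms: paraformaldehyde (formaldehyde unit), C=O
Why: Magnesium-mediated ortho-formylation (Casnati–Skattebøl): the Mg phenoxide delivers formaldehyde to the only ortho C–H (C6) and a second formaldehyde oxidizes the benzylic alkoxide by hydride transfer.

**Step 2**
Reactants: 2 3,4-dibromo-2-hydroxybenzaldehyde
Product: 3 3,4-dibromobenzene-1,2-diol (3,4-dibromocatechol)
Conditions: 30% H2O2, NaOH, H2O/THF, 0 °C → rt, Ar; then HCl
Reagents that add atoms: hydrogen peroxide, OO
Why: Dakin oxidation: the ortho phenoxide drives aryl migration in the peroxide adduct and the aryl formate is hydrolysed in situ, while the bromines are inert.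

**Step 3**
Reactants: 4 1-bromo-2,4,6-trimethoxybenzene
Product: 5 2-bromobenzene-1,3,5-triol (2-bromophloroglucinol)
Conditions: BBr3 (4 equiv), CH2Cl2, −78 °C → rt; then ice-water
Reagents that add atoms: none
Why: BBr3 ether cleavage (Lewis-acid demethylation): bromide attacks the O-methyl of each boron-complexed ether and the aryl C–Br bond should not be touched at low temperature.

**Step 4**
Reactants: 5 2-bromobenzene-1,3,5-triol
Product: 6 2-bromo-4,6-bis[(dimethylamino)methyl]benzene-1,3,5-triol
Conditions: CH2(NMe2)2 (2.3 equiv), EtOH, 0 °C → rt, Ar; precipitated betaine filtered and used promptly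
Reagents that add atoms: N,N,N',N'-tetramethylmethanediamine, CN(C)CN(C)C
Why: Phenolic Mannich aminomethylation: the acidic phloroglucinol protonates the aminal to CH2=NMe2+, which attacks the only two ring C–H positions (each ortho/para to all three OH), and low temperature with excess aminal should keep the first arm from ionizing before the second is installed.

**Step 5**
Reactants: 6 2-bromo-4,6-bis[(dimethylamino)methyl]benzene-1,3,5-triol; 3 3,4-dibromobenzene-1,2-diol (6 equiv)
Product: 10 vidalol B, via aminomethyl o-quinone methide 7 (not isolated), via monobenzylated Mannich base 8 (not isolated), via second o-quinone methide 9 (not isolated)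
Conditions: 3 (6 equiv), AcOH (4 equiv), HFIP, 60 °C, Ar, slow addition of 6; excess 3 recovered
Reagents that add atoms: none
Why: In HFIP/AcOH each ArCH2–NMe2 arm of 6 is N-protonated and expelled as Me2NH by the two ortho hydroxyls and the para hydroxyl of the central ring, giving an o-quinone methide (7, then 9; O-protonated it is a 2,4,6-trihydroxybenzyl cation) whose exocyclic CH2 is attacked by C5 of 3,4-dibromocatechol in a Friedel–Crafts (vinylogous Michael) addition, and tautomerization restores both aromatic rings; the second pass joins the mono-adduct 8 (through 9) to the second catechol and completes the target without any protecting group. The closest known reaction type is the benzylation of phenols by o-quinone methides released from phenolic Mannich bases (gramine-type alkylation), the classical way to the methylene bridge of bis-phloroglucinols, run here under HFIP conditions known for Friedel–Crafts benzylation of phenols. No ring is closed and no stereocentre is created. Site selectivity on the catechol is needed and comes from its substitution: C5 is para to the C2 hydroxyl (the OH flanked by Br, for which C5 is the only free ortho/para position), C6 is only ortho to the C1 hydroxyl, and catechols are alkylated at the para-type position. Cross-coupling must win over self-condensation, which is secured because the central ring has no C–H left (C2 carries Br), is kept in the N-protonated, non-phenolate form, and meets a sixfold excess of 3 under slow addition; O-alkylation by an o-quinone methide is reversible, so material should funnel to the C-benzylated product.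

**Compound list**
1 | 2,3-dibromophenol | Oc1cccc(Br)c1Br | starting material
2 | 3,4-dibromo-2-hydroxybenzaldehyde | O=Cc1ccc(Br)c(Br)c1O | intermediate
3 | 3,4-dibromobenzene-1,2-diol | Oc1ccc(Br)c(Br)c1O | intermediate
4 | 1-bromo-2,4,6-trimethoxybenzene | COc1cc(OC)c(Br)c(OC)c1 | starting material
5 | 2-bromobenzene-1,3,5-triol | Oc1cc(O)c(Br)c(O)c1 | intermediate
6 | 2-bromo-4,6-bis[(dimethylamino)methyl]benzene-1,3,5-triol | CN(C)Cc1c(O)c(Br)c(O)c(CN(C)C)c1O | intermediate
7 | 2-bromo-4-[(dimethylamino)methyl]-3,5-dihydroxy-6-methylidenecyclohexa-2,4-dien-1-one (not isolated) | C=C1C(=O)C(Br)=C(O)C(CN(C)C)=C1O | intermediate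
8 | 2-bromo-4-[(2,3-dibromo-4,5-dihydroxyphenyl)methyl]-6-[(dimethylamino)methyl]benzene-1,3,5-triol (not isolated) | CN(C)Cc1c(O)c(Br)c(O)c(Cc2cc(O)c(O)c(Br)c2Br)c1O | intermediate
9 | 2-bromo-4-[(2,3-dibromo-4,5-dihydroxyphenyl)methyl]-3,5-dihydroxy-6-methylidenecyclohexa-2,4-dien-1-one (not isolated) | C=C1C(=O)C(Br)=C(O)C(Cc2cc(O)c(O)c(Br)c2Br)=C1O | intermediate
10 | vidalol B, 2-bromo-4,6-bis[(2,3-dibromo-4,5-dihydroxyphenyl)methyl]benzene-1,3,5-triol | Oc1cc(Cc2c(O)c(Br)c(O)c(Cc3cc(O)c(O)c(Br)c3Br)c2O)c(Br)c(Br)c1O | target

**Summary**
Total step count: 5 (convergent, 2 + 2 + 1).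
Longest linear sequence: 3 steps (steps 1, 2, 5 or steps 3, 4, 5).

**Steps most likely to fail**

Step 5. What may go wrong: self-condensation, in which an o-quinone methide attacks the electron-rich central ring of another molecule at a substituted carbon (ipso attack with loss of an aminomethyl arm or of Br+) and gives methylene-bridged oligomers. The reaction may also stall after one arm, or alkylate C6 of the catechol. The fallback uses known chemistry, sets out from 4 and returns at 10. It keeps the central ring as its trimethyl ether, so that the ring is no longer nucleophilic and the electrophile is a simple benzylic cation. Rieche formylation of 4 (Cl2CHOMe, TiCl4, CH2Cl2, 0 °C → rt) at both free positions should give 5-bromo-2,4,6-trimethoxyisophthalaldehyde F1. NaBH4 (MeOH/THF, 0 °C) should reduce it to (5-bromo-2,4,6-trimethoxy-1,3-phenylene)dimethanol F2. Twofold acid-catalysed Friedel–Crafts benzylation of 3 (5 equiv) with F2 (TsOH cat., HFIP, rt) forms the same two CH2–C5 bonds and should give tri-O-methylvidalol B F3. BBr3 (CH2Cl2, −78 → 0 °C) then cleaves the three methyl ethers to 10.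

Step 4. What may go wrong: methylene bridging. The mono-Mannich base still has a free, very nucleophilic ring C–H; if it loses Me2NH, the resulting o-quinone methide is captured by a second phloroglucinol ring before the second arm is installed. The fallback sets out from 5 and returns at 6. Both C1 units are introduced at the aldehyde level, where they deactivate the ring and cannot ionize. Vilsmeier–Haack diformylation of 5 (POCl3, DMF, EtOAc, 0 °C → rt, then H2O) should give 5-bromo-2,4,6-trihydroxyisophthalaldehyde F4. Double reductive amination (Me2NH, NaBH(OAc)3, AcOH, THF, rt) should convert F4 into 6 at a stage where no ring C–H is left.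

Step 2. What may go wrong: migration of hydride instead of the electron-poor aryl group in the peroxide adduct (leading to the salicylic acid), and over-oxidation of the catechol by alkaline peroxide. The fallback sets out from 1 and returns at 3, replacing formylation/oxidation with a directed C–H oxygenation. Carbamoylation of 1 (Me2NCOCl, K2CO3, MeCN) should give 2,3-dibromophenyl dimethylcarbamate F5. Ruthenium-catalysed, carbamate-directed ortho C–H hydroxylation ([RuCl2(p-cymene)]2 cat., PhI(OCOCF3)2, TFA/TFAA, 80 °C) at the only ortho C–H should give 2,3-dibromo-6-hydroxyphenyl dimethylcarbamate F6. Hydrolysis (NaOH, EtOH/H2O, reflux, Ar; then HCl) should release 3.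

**Further compounds**
F1 | step 5 | 5-bromo-2,4,6-trimethoxyisophthalaldehyde | COc1c(C=O)c(OC)c(Br)c(OC)c1C=O
F2 | step 5 | (5-bromo-2,4,6-trimethoxy-1,3-phenylene)dimethanol | COc1c(CO)c(OC)c(Br)c(OC)c1CO
F3 | step 5 | tri-O-methylvidalol B, 5,5'-[(5-bromo-2,4,6-trimethoxy-1,3-phenylene)bis(methylene)]bis(3,4-dibromobenzene-1,2-diol) | COc1c(Cc2cc(O)c(O)c(Br)c2Br)c(OC)c(Br)c(OC)c1Cc1cc(O)c(O)c(Br)c1Br
F4 | step 4 | 5-bromo-2,4,6-trihydroxyisophthalaldehyde | O=Cc1c(O)c(Br)c(O)c(C=O)c1O
F5 | step 2 | 2,3-dibromophenyl dimethylcarbamate | CN(C)C(=O)Oc1cccc(Br)c1Br
F6 | step 2 | 2,3-dibromo-6-hydroxyphenyl dimethylcarbamate | CN(C)C(=O)Oc1c(O)ccc(Br)c1Br
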